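Decide first what you follow through the four flasks: not the G you read, but its ratio to the L you read.

| flask | L | Q | remark | time |
|---|---|---|---|---|
| Sunday's | 0.060 M | 67 µM | run made earlier |  |
| Friday's | 0.49 M | 67 µM | run made earlier |  |
| blue | 0.080 M | 67 µM |  | 8.0 h |
| teal | 0.15 M | 67 µM |  | 8.0 h |
| green | 0.30 M | 67 µM |  | 8.0 h |
| violet | 0.60 M | 67 µM |  | 8.0 h |

- Sunday's (time / h: G / %, L / %): 0.417: 0.5, 99.2; 1.33: 1.5, 96.0; 2.50: 3.7, 93.2; 3.00: 4.6, 91.7; 5.00: 7.2, 87.7; 6.00: 7.8, 86.3; 8.00: 9.8, 82.6
- Friday's (time / h: G / %, L / %): 1.00: 1.9, 96.4; 2.50: 4.8, 91.2; 3.00: 4.8, 89.6; 5.00: 7.2, 84.4; 6.00: 9.2, 82.4; 8.00: 10.9, 78.4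

(each reading ± 0.5 percentage points)

- a reading or a percentage of G counts all its forms, free or not
- the concentration of G that is asked is that of its free form alone
- "hardly changes" means that all values lie within two and a half points (for a concentration: within two and a half percent of the largest)
- a reading of L is of its free form alone

- [G] (only what is free in solution) at the end for blue, teal, green, violet, in this order
- the course of these numbers from the first flask to the last (falls, then rises / rises, then falls / hardly changes / falls all the way / rises all the way)

1. Take the main step alone, L going to G under Q. Sunday's run reaches 9.8% at the end and Friday's 10.9%, so conversion looks nearly independent of the charge. Free [G] would then follow the charge: Sunday's percentage on blue gives 0.00784 M, and Friday's on violet gives 0.0654 M.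

2. Add a complex of one L with one G. Sunday's L falls to 82.6%, so more L is lost than G is read. The complex holds two L but reads as one G, so if nothing else takes L, the gap 7.6 percentage points is the complex, and free G is 2.2 points. As a pre-equilibrium this gives a reading of K = 69.7 L mol⁻¹. It is a loose reading, since that free share carries a scatter of 1.1 points.

Now define ρ, the G reading divided by the L reading at the same moment. Then [G] = ρ[L]/(1 + K[L]), and once K[L] is large, [G] approaches the ceiling ρ/K, in which the charge has cancelled. Sunday's ρ is 0.119, and Friday's is 0.139. The ceilings, as readings, are 0.00171 M and 0.00199 M, so a charge raised by a factor of 8.17 moves the ceiling by a factor of 1.17.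

3. Add the rest. Friday's G gains 4.8% in the first 2.50 h but 3.7 points in the last 3.00 h, so Friday's readings slow down. I can't name it, but ρ at the end already carries it. Neither run reads ρ at the charges between them. My commitment is that the row follows ρ and stays below those ceilings, rising slightly if ρ stays between the two values.

The forecast gives 0.00145 M, 0.0016 M, 0.00175 M and 0.0019 M, so that the row rises all the way, holding that “formation is roughly first order in L”.

The flasks give 8.19 × 10⁻⁴ M, 0.00143 M, 0.00134 M and 5.40 × 10⁻⁴ M: the row rises, then falls, turning at 0.21 M.

    L + Q → G + Q, rate k1*[L]^2.5*[Q]/(1 + ([L]/Kh1)^2.5) (0.148 M, k = 297 L²·⁵ mol⁻²·⁵ min⁻¹)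
    L + G ⇌ D, settled at all times (K = 180 L mol⁻¹)
    L + Q → E (k = 0.00349 L mol⁻¹ min⁻¹)
    L + G → J (k = 0.0151 L mol⁻¹ min⁻¹)

At the end ρ runs 0.161, 0.272, 0.248 and 0.0982 from blue to violet, so teal stands above Sunday's 0.119 and violet below Friday's 0.139, and ρ rises and falls as the row does. Violet ends with Q at 40.3% of its charge and teal with Q at 81.8% of its charge, and ρ divided by [G] is 190 L mol⁻¹ in teal and 182 L mol⁻¹ in violet.

The runs come from a simulation on assumed constants, and the scatter is random.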